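**Strategy**

The ring (cyclohexanol numbering: C1 carbinol, C2 CH, C3 quaternary C, C4 CHBr) is disconnected at C2–C3. Bromine at C4, the C2–C3 bond and the C1 hydroxyl are the imprint of two anti additions across the E-trisubstituted olefins of an acyclic 1,5-diene. The precursor is therefore an open-chain hexadecatetraene diacetate whose only stereocentre, the side-chain carbinol, comes from Sharpless epoxidation of farnesol. A vanadium bromoperoxidase then does in one operation what no small reagent does selectively: Br+ delivery to one face of the 10,11-olefin, chair closure of the six-membered ring and capture of the C1 cation by water, which sets all four ring stereocentres.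

Key step: step 7

Remark: chain locants C1–C16 are those of hexadecatetraene 8; boronate 7 and a V-BPO preparation are taken as purchasable, and the route is written for an enzyme variant that shows with 9 the facial preference needed for the (4S) C–Br centre.

**Route**

Step 1
Reactants: 1 (2E,6E)-farnesol
Product: 2 (2S,3S)-2,3-epoxyfarnesol
Conditions: Ti(OiPr)4 (5 mol %), L-(+)-DET (7 mol %), t-BuOOH, 4 Å MS, CH2Cl2, −20 °C
Reagents that add atoms: tert-butyl hydroperoxide, CC(C)(C)OO
Why: Sharpless asymmetric epoxidation engages only the allylic-alcohol olefin and, with L-(+)-tartrate, delivers oxygen to the face that gives the (2S,3S)-epoxide, which fixes the future side-chain carbinol centre.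

Step 2
Reactants: 2 (2S,3S)-2,3-epoxyfarnesol
Product: 4 (3S,6E)-nerolidol, via epoxy iodide 3 (not isolated)
Conditions: PPh3, imidazole, I2, THF, 0 °C; then Zn dust, AcOH, 0 °C → rt
Reagents that add atoms: none
Why: Appel-type iodination of the primary alcohol and zinc-induced reductive β-elimination of the 2,3-epoxy iodide break only the C2–O bond, so the C3–O bond and its (S) configuration pass unchanged into the tertiary allylic alcohol.

Step 3
Reactants: 4 (3S,6E)-nerolidol
Product: 5 (3S)-12-hydroxynerolidol
Conditions: SeO2 (0.2 equiv), t-BuOOH, salicylic acid (0.1 equiv), CH2Cl2, 0 °C → rt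
Reagents that add atoms: selenium dioxide, O=[Se]=O (oxygen carrier); tert-butyl hydroperoxide, CC(C)(C)OO
Why: The SeO2/t-BuOOH allylic oxidation (ene reaction then [2,3]-shift) is expected to pick the (E)-methyl of the terminal isopropylidene group and to return the (E)-allylic alcohol, the tertiary carbinol being a spectator.

Step 4
Reactants: 5 (3S)-12-hydroxynerolidol
Product: 6 (3S)-12-bromonerolidol
Conditions: CBr4, PPh3, CH2Cl2, 0 °C
Reagents that add atoms: carbon tetrabromide, BrC(Br)(Br)Br
Why: The Appel reaction converts the primary allylic alcohol by SN2 displacement, while the tertiary alcohol is too hindered to form an alkoxyphosphonium ion at this temperature.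

Step 5
Reactants: 6 (3S)-12-bromonerolidol; 7 (E)-3-hydroxy-3-methylbut-1-enylboronic acid pinacol ester
Product: 8 tetraene diol
Conditions: Pd(PPh3)4 (5 mol %), K2CO3, THF/H2O, 45 °C
Reagents that add atoms: none
Why: Suzuki–Miyaura allyl–alkenyl coupling (oxidative addition to the primary allylic bromide, transmetalation, reductive elimination at the less hindered allyl terminus) should build the skipped diene with both E geometries retained and the free tertiary alcohols untouched.

Step 6
Reactants: 8 tetraene diol
Product: 9 tetraene diacetate
Conditions: Ac2O, DMAP, Et3N, CH2Cl2, 40 °C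
Reagents that add atoms: acetic anhydride, CC(=O)OC(C)=O
Why: DMAP-catalysed acylation esterifies both tertiary alcohols under basic, non-ionising conditions, which masks O3 as a non-nucleophilic group and deactivates the vinyl and 13,14-olefins for the key step.

Step 7
Reactants: 9 tetraene diacetate
Product: 11 ring-closed bromo alcohol diacetate, via bromiranium ion 10 (not isolated)
Conditions: vanadium bromoperoxidase (variant picked from a panel to give 11), KBr, H2O2 (slow addition), Na3VO4 (cat.), MES buffer pH 6.5/t-BuOH, 25 °C
Reagents that add atoms: potassium bromide, [K+].[Br-]; water, O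
Why: The vanadium bromoperoxidase oxidises bromide with H2O2 to an enzyme-held Br+ donor that converts the 10,11-olefin of 9 into bromiranium ion 10, whose tertiary carbon is attacked anti to bromine by C6 of the 6,7-olefin while water adds at C7 anti to the new C–C bond. The closest known reaction type is the haloperoxidase-mediated brominative cation–olefin cyclisation of acyclic terpenoids (nerolidol to snyderol-type bromocyclohexanes). The ring closes in a 6-endo mode with respect to both the bromiranium ion and the terminating olefin, through a chair in which bromine and the C5 chain are equatorial. The C–Br centre (ring C4) is set by the face of Br+ delivery, which is the enzyme's contribution; the quaternary centre (ring C3) follows from anti opening and the 10E geometry, the ring CH (C2) from the 6E geometry in the chair, and the carbinol centre (ring C1) from equatorial water attack anti to the new bond and trans to the axial C3 methyl. The step needs site selectivity among four olefins and water as the only terminator: the vinyl and 13,14-olefins are deactivated by their allylic acetoxy groups and lower substitution, the acetate on O3 removes the internal oxygen nucleophile that would otherwise give bromo-ethers at the 6,7-olefin or at the C7 cation, and of the two trisubstituted olefins only the 10,11-bromiranium ion has a low-barrier six-membered exit, bromiranium formation being reversible in the bromide-rich medium.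

Step 8
Reactants: 11 ring-closed bromo alcohol diacetate
Product: 12 target bromo triol
Conditions: K2CO3, MeOH, 40 °C
Reagents that add atoms: none
Why: Base-catalysed transesterification cleaves both tertiary acetates by acyl–oxygen fission, so no stereocentre is touched, and the equatorial neopentyl bromide has no anti-periplanar hydrogen for E2 and is shielded against SN2.

**Compound list**

1 | (2E,6E)-farnesol, (2E,6E)-3,7,11-trimethyldodeca-2,6,10-trien-1-ol | OC/C=C(\C)CC/C=C(\C)CCC=C(C)C | starting material
2 | (2S,3S)-2,3-epoxyfarnesol, [(2S,3S)-3-methyl-3-[(3E)-4,8-dimethylnona-3,7-dien-1-yl]oxiran-2-yl]methanol | OC[C@@H]1O[C@@]1(C)CC/C=C(\C)CCC=C(C)C | intermediate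
3 | epoxy iodide, (2R,3S)-2-(iodomethyl)-3-methyl-3-[(3E)-4,8-dimethylnona-3,7-dien-1-yl]oxirane | IC[C@@H]1O[C@@]1(C)CC/C=C(\C)CCC=C(C)C | intermediate (not isolated)
4 | (3S,6E)-nerolidol, (3S,6E)-3,7,11-trimethyldodeca-1,6,10-trien-3-ol | C=C[C@@](C)(O)CC/C=C(\C)CCC=C(C)C | intermediate
5 | (3S)-12-hydroxynerolidol, (2E,6E,10S)-2,6,10-trimethyldodeca-2,6,11-triene-1,10-diol | C=C[C@@](C)(O)CC/C=C(\C)CC/C=C(\C)CO | intermediate
6 | (3S)-12-bromonerolidol, (3S,6E,10E)-12-bromo-3,7,11-trimethyldodeca-1,6,10-trien-3-ol | C=C[C@@](C)(O)CC/C=C(\C)CC/C=C(\C)CBr | intermediate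
7 | (E)-2-methyl-4-(4,4,5,5-tetramethyl-1,3,2-dioxaborolan-2-yl)but-3-en-2-ol | CC(C)(O)/C=C/B1OC(C)(C)C(C)(C)O1 | starting material
8 | tetraene diol, (3S,6E,10E,13E)-3,7,11,15-tetramethylhexadeca-1,6,10,13-tetraene-3,15-diol | C=C[C@@](C)(O)CC/C=C(\C)CC/C=C(\C)C/C=C/C(C)(C)O | intermediate
9 | tetraene diacetate, (3S,6E,10E,13E)-3,7,11,15-tetramethylhexadeca-1,6,10,13-tetraene-3,15-diyl diacetate | C=C[C@@](C)(OC(C)=O)CC/C=C(\C)CC/C=C(\C)C/C=C/C(C)(C)OC(C)=O | intermediate
10 | bromiranium ion, (10S,11S)-10,11-bromiranium ion of 9 (C9 and the C11 methyl cis on the three-membered ring) | C=C[C@@](C)(OC(C)=O)CC/C=C(\C)CC[C@@H]1[Br+][C@@]1(C)C/C=C/C(C)(C)OC(C)=O | intermediate (not isolated)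
11 | ring-closed bromo alcohol diacetate, (1S,2S,3S,4S)-4-bromo-1,3-dimethyl-2-[(3S)-3-acetoxy-3-methylpent-4-en-1-yl]-3-[(2E)-4-acetoxy-4-methylpent-2-en-1-yl]cyclohexan-1-ol | C=C[C@@](C)(OC(C)=O)CC[C@H]1[C@](C)(C/C=C/C(C)(C)OC(C)=O)[C@@H](Br)CC[C@]1(C)O | intermediate
12 | target, (1S,2S,3S,4S)-4-bromo-2-[(3S)-3-hydroxy-3-methylpent-4-en-1-yl]-3-[(2E)-4-hydroxy-4-methylpent-2-en-1-yl]-1,3-dimethylcyclohexan-1-ol | C=C[C@@](C)(O)CC[C@H]1[C@](C)(C/C=C/C(C)(C)O)[C@@H](Br)CC[C@]1(C)O | target

**Step count and risks**

Total step count: 8. Longest linear sequence: 8 steps (1 → 12).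

Steps most likely to fail:

1. Step 7 (key step). The enzyme may fail to discriminate between the 6,7- and 10,11-olefins or between the two faces of the 10,11-olefin. Turnover may be poor with the lipophilic diacetate. The C7 cation may lose a proton to give olefin isomers instead of being hydrated. The fallback sets out from 9 and comes back at 11. Treatment of 9 with Hg(OTf)2·PhNMe2 in MeNO2 containing a few equivalents of water at −20 °C, then aqueous KBr, should give the water-trapped monocyclic organomercuric bromide F1; metal-induced cyclisation with hydroxyl termination is a known reaction of polyprenyl esters. Brominative demercuration (Br2, LiBr, pyridine, O2) should then give 11. No facial control is asked of the reagent here: 11 would be separated by chromatography from its C–Br epimer and from the ring-antipodal series, which is diastereomeric because of the (3S) side-chain centre.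

2. Step 3. The oxidation may spread to the internal allylic positions, run on to the enal, or ionise the tertiary allylic alcohol. The fallback sets out from 4 and comes back at 5. Terminal-selective bromohydrin formation (NBS, THF/H2O, 0 °C) should give the bromohydrin F2. Ring closure (K2CO3, MeOH) gives the 10,11-epoxide F3, and periodic acid cleavage (H5IO6, THF/H2O) gives the trisnor aldehyde F4. E-selective Wittig olefination with ethyl 2-(triphenylphosphoranylidene)propanoate gives the enoate F5, and DIBAL-H reduction (CH2Cl2, −78 °C) gives 5.

3. Step 5. Isomerisation of the π-allyl intermediate may erode the 10E geometry or give branched coupling, and protodeboronation or homocoupling may consume the boronate. The fallback sets out from 6 and comes back at 8. Copper-catalysed allylation of 2-methylbut-3-yn-2-ol with 6 (CuI, K2CO3, NaI, DMF, rt) should give the skipped enyne diol F6. Hydroxyl-directed trans-hydroalumination of the propargylic alcohol (Red-Al, THF, 0 °C → rt) then gives the (13E)-olefin of 8.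

Further compounds
F1 | step 7 | organomercuric bromide, 11 with HgBr in place of Br at ring C4 | C=C[C@@](C)(OC(C)=O)CC[C@H]1[C@](C)(C/C=C/C(C)(C)OC(C)=O)[C@@H]([Hg]Br)CC[C@]1(C)O
F2 | step 3 | bromohydrin, (3S,6E,10RS)-10-bromo-3,7,11-trimethyldodeca-1,6-diene-3,11-diol | C=C[C@@](C)(O)CC/C=C(\C)CCC(Br)C(C)(C)O
F3 | step 3 | 10,11-epoxide, (3S,6E,10RS)-10,11-epoxy-3,7,11-trimethyldodeca-1,6-dien-3-ol | C=C[C@@](C)(O)CC/C=C(\C)CCC1OC1(C)C
F4 | step 3 | trisnor aldehyde, (4E,8S)-8-hydroxy-4,8-dimethyldeca-4,9-dienal | C=C[C@@](C)(O)CC/C=C(\C)CCC=O
F5 | step 3 | enoate, ethyl (2E,6E,10S)-10-hydroxy-2,6,10-trimethyldodeca-2,6,11-trienoate | C=C[C@@](C)(O)CC/C=C(\C)CC/C=C(\C)C(=O)OCC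
F6 | step 5 | skipped enyne diol, (3S,6E,10E)-3,7,11,15-tetramethylhexadeca-1,6,10-trien-13-yne-3,15-diol | C=C[C@@](C)(O)CC/C=C(\C)CC/C=C(\C)CC#CC(C)(C)O
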